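(The constants used here are those of an exercise; the rest is arithmetic.)

The ratio to carry through these flasks is the capture number: k3 times the charge of E times the run time, which says how far Q + X → Q.X can go in a run with both partners standing at the full charge of E.

    X → G (k1 = 2.47 × 10⁻⁴ min⁻¹)
    Z ⇌ Q.X, rate k2*(cs2 - [Q.X]) while solid is left; crystals form when [Q.X] > cs2 (cs2 = 19 mM, k2 = 0.0781 min⁻¹)
    Q + X → Q.X (k3 = 0.0841 L mol⁻¹ min⁻¹)
    E → X (k4 = 0.00524 min⁻¹)

| flask | E | Q | time |
|---|---|---|---|
| birch | 0.050 M | 0.700 equiv | 8.0 h |
| cedar | 0.050 M | 0.910 equiv | 8.0 h |

- what is said of Q.X includes Z
- Z is a solid; its amount is given per volume of the solution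
- run time (birch): 8.0 h

* which of these there is most of at the end, counted by the E in it, birch (E / X / Q.X)
* which of these there is most of at the end, counted by the E in it, cedar (E / X / Q.X)
* how much there is at the end of the one of these that leads, in percent of the E charged: birch
* how much there is at the end of the one of these that leads, in percent of the E charged: cedar

In fractions of the E charged, the capture number is 2.02 for birch and for cedar, which differ in the Q charged. In the first instants X stands at zero, so no Q.X forms, and E feeds X by first-order decay. By the middle of the run E is down to 28.4%; X has built up, Q is falling, and capture, pseudo-first-order in X at any given Q, is under way. X → G is left out of this reckoning because its half-life of 47 h is longer than the run of 8.0 h. Towards the end E stands at 8.08%, so 91.9% has been released. Crystals appear once dissolved Q.X passes 38.0% of the charge, but Z counts as Q.X and step 3 has no back step.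

Now each curve is replaced by its mean. Released E averages m = 63.5% over the run. Q.X, drawn as a straight line up to its end fraction p, averages p/2, and that amount is taken from m and from a, the equivalents of Q. So p equals the capture number times (a − p/2) times (m − p/2). This reckoning gives p = 42.0% in birch, leaving 49.9% as X, more than Q.X. In cedar it gives p = 50.6%, more than the 41.3% left as X.

The forecast names X at 47% for birch and Q.X at 48% for cedar, since “the extra Q in cedar puts Q.X ahead of X”; its leaders are those reckoned here, at lower figures.

The flask gives X at 47.2% in birch and Q.X at 48.2% in cedar, where cedar's p stood 2.4 percentage points high. Cedar ends with 47.0% of its Q still free. Setting X equal to Q.X, the capture number puts the turn at 0.792 equiv; the computed turn is 0.790 equiv. For the neighbour of cedar charged with 0.550 equiv of Q, below the turn, the same capture number gives p = 34.9%. That flask ends with 32.9% Q.X, and X holds most of the E.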